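Readings and results were computed with made-up constants, and the scatter is random.

**The pitfall.** Do not take Wednesday's last target reading, 54%, as a ceiling for amber and green. It was read at 5.00 min, with substrate still reading 22%.

| flask | substrate | reagent | free catalyst | remark | time |
|---|---|---|---|---|---|
| Monday's | 0.10 M | 0.12 M | 0.043 mM | run made earlier |  |
| Wednesday's | 0.10 M | 0.12 M | 0.62 mM | run made earlier |  |
| Friday's | 0.10 M | 0.11 M | 0.10 mM | run made earlier |  |
| amber | 0.025 M | 0.120 M | 0.40 mM |  | 10 min |
| grey | 0.30 M | 0.120 M | 0.030 mM |  | 10 min |
| green | 0.10 M | 0.200 M | 0.40 mM |  | 10 min |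
| red | 0.10 M | 0.120 M | 0.10 mM |  | 10 min |
| teal | 0.15 M | 0.0400 M | 0.10 mM |  | 10 min |

| run | time / min | target / % | substrate / % |
|---|---|---|---|
| Monday's | 0.417 | 0 | 99 |
| Monday's | 1.33 | 0 | 96 |
| Monday's | 2.50 | 6 | 94 |
| Monday's | 4.00 | 8 | 91 |
| Monday's | 5.00 | 8 | 91 |
| Wednesday's | 0.417 | 6 | 91 |
| Wednesday's | 1.33 | 25 | 70 |
| Wednesday's | 2.50 | 42 | 53 |
| Wednesday's | 4.00 | 50 | 32 |
| Wednesday's | 5.00 | 54 | 22 |
| Friday's | 1.00 | 6 | 96 |
| Friday's | 2.00 | 5 | 91 |
| Friday's | 3.00 | 12 | 89 |
| Friday's | 4.00 | 15 | 86 |
| Friday's | 5.00 | 16 | 80 |

(each reading ± 1.5 percentage points)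

- the earlier runs were read with a standard deviation of 1.5 percentage points

- the flasks by amount of target, in percent of the substrate charged, highest first, at 10 min (amber / grey / green / red / teal)
- the amount of target, in percent of the substrate charged of the flask you put first, at 10 min
- the amount of target, in percent of the substrate charged of the flask you put last, at 10 min

**Bench rule.** Treat substrate as first order, with a rate proportional to the catalyst charged. Scale Wednesday's exponent by catalyst and time. Amber and green then keep 14.2% of their substrate. Now count substrate gone as target made: 85.8% each.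

**The border.** Wednesday breaks that count. From 2.50 min to 5.00 min, substrate fell 31 points and target rose 12 points. So a share 0.613 of that fall went missing.

Suppose target and reagent compete for free catalyst, and one reagent goes per substrate. The missing share n then equals s, times target over reagent left, both in moles. Take ρ, substrate charge over reagent charge: 0.833 on Wednesday. Over that stretch, target averaged 48.0% of the substrate charge. Reagent was not read; reckoned from the substrate gone, reagent left averaged 47.9% of its own. So n = s·ρ·(target fraction)/(reagent fraction), and s, the competition number, a selectivity factor, reads 0.734, with the scatter of these readings. The catalyst charge does not appear in this expression.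

**My reckoning.** No target is charged, so n starts at zero in amber and green; lose about n/2 of the substrate gone. Amber has ρ = 0.208, less than green's 0.500. At full count, n is 0.160 for amber and 0.552 for green. Target comes to 78.9% in amber and 62.1% in green. I put amber first.

**The forecast.** It differs: green > amber > red > teal > grey, top 52% (44% to 62%), low 9% (3% to 13%). Its grounds for first place: “Extra reagent favours green slightly.” Its top is close to Wednesday's last reading taken over.

**The result.** The flasks give amber > green > red > teal > grey, with amber at 82.9% and grey at 7.31%.

    target + free catalyst ⇌ isomer of the product + free catalyst, rate k1*[free catalyst]*[target] forward; the back reaction follows from the equilibrium constant (K = 6.20, k = 1200 M⁻¹ min⁻¹)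
    reagent + free catalyst ⇌ catalyst intermediate A (K = 290 M⁻¹, k = 1700 M⁻¹ min⁻¹)
    catalyst intermediate C → free catalyst + target (k = 1500 min⁻¹)
    catalyst intermediate A → catalyst intermediate B (k = 2000 min⁻¹)
    substrate + catalyst intermediate B → catalyst intermediate C (k = 580 M⁻¹ min⁻¹)

**Same reckoning.** The missing part is now isomer of the product. Put in the flask's own amounts. Amber at 10.0 min has n = 0.156, which gives 6.98% isomer against 6.39% simulated. Now read grey later, at 25 min, with ρ = 2.50. Target stands at 14.4%, unbound reagent at 55% of its charge and substrate at 82.2%. So n = 0.476, which gives 4.24% isomer. Grey at 25.0 min holds 3.48% isomer of the product.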